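## Retrosynthetic overview

1. The furan ring is the only ring made, and it is closed last by 5-endo-dig cycloisomerisation of an o-hydroxy diaryl alkyne; both benzene rings are bought.
2. The diaryl alkyne comes from a Sonogashira union of a 2,6-diprenyl aryl acetylene (A ring) with a 3-prenyl-2,4-dioxygenated aryl iodide (B ring), all phenols carried as MOM ethers.
3. A ring: 3,5-dihydroxybenzaldehyde, MOM protection, 2,6-dibromination, double Stille prenylation, Ohira–Bestmann homologation.
4. B ring: resorcinol bis-MOM ether, two successive directed ortho-metalations (C2 prenylation, then C4 iodination).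

Assumption: the target has no stereocentre and its three C=C bonds are CH=CMe2 (no E/Z), so "single enantiomer" does not apply and the route delivers the one achiral structure. 1,3-Bis(methoxymethoxy)benzene is taken as a catalogue compound (otherwise one extra step from resorcinol and MOMCl).

## Route

**Step 1**
Reactants: 1 3,5-dihydroxybenzaldehyde
Product: 2 3,5-bis(methoxymethoxy)benzaldehyde
Conditions: MOMCl (2.6 equiv), i-Pr2NEt (3 equiv), CH2Cl2, 0 °C to rt
Reagents that add atoms: chloromethyl methyl ether (MOMCl), COCCl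
Why: O-alkylation of both phenols (MOM acetal formation) gives ethers that survive NBS, Pd, K2CO3/MeOH and amine bases; no stereocentre.

**Step 2**
Reactants: 2 3,5-bis(methoxymethoxy)benzaldehyde
Product: 3 2,6-dibromo-3,5-bis(methoxymethoxy)benzaldehyde
Conditions: NBS (2.2 equiv), DMF, 0 to 40 °C, dark
Reagents that add atoms: N-bromosuccinimide, O=C1CCC(=O)N1Br
Why: Electrophilic aromatic bromination goes to C2 and C6 (each para to one OMOM and ortho to the other), while C4 between two OMOM groups is spared, as in the 2,6-dihalogenation of 3,5-dimethoxyphenyl compounds.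

**Step 3**
Reactants: 3 2,6-dibromo-3,5-bis(methoxymethoxy)benzaldehyde
Product: 4 3,5-bis(methoxymethoxy)-2,6-bis(3-methylbut-2-en-1-yl)benzaldehyde
Conditions: prenyl-SnBu3 (3 equiv), Pd(PPh3)4 (10 mol %), toluene, 110 °C
Reagents that add atoms: tributyl(3-methylbut-2-en-1-yl)stannane, CCCC[Sn](CCCC)(CCCC)CC=C(C)C
Why: Twofold Migita–Kosugi–Stille coupling, with oxidative addition helped by the ortho-formyl group and C–C bond formation at the unsubstituted allyl terminus giving the linear prenyl groups; aldehyde and MOM ethers are inert.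

**Step 4**
Reactants: 4 3,5-bis(methoxymethoxy)-2,6-bis(3-methylbut-2-en-1-yl)benzaldehyde
Product: 5 3-ethynyl-1,5-bis(methoxymethoxy)-2,4-bis(3-methylbut-2-en-1-yl)benzene
Conditions: Bestmann–Ohira reagent (2 equiv), K2CO3 (3 equiv), MeOH/THF, rt to 40 °C
Reagents that add atoms: dimethyl (1-diazo-2-oxopropyl)phosphonate, COP(=O)(OC)C(=[N+]=[N-])C(C)=O
Why: Ohira–Bestmann (Seyferth–Gilbert) homologation turns the aldehyde into the terminal alkyne under mild basic conditions that leave MOM ethers and prenyl groups alone.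

**Step 5**
Reactants: 6 1,3-bis(methoxymethoxy)benzene
Product: 8 1,3-bis(methoxymethoxy)-2-(3-methylbut-2-en-1-yl)benzene, via 2-lithio-1,3-bis(methoxymethoxy)benzene 7 (not isolated)
Conditions: n-BuLi (1.1 equiv), THF, 0 °C, 1 h; then CuI (10 mol %), prenyl bromide (1.3 equiv), −78 °C to rt
Reagents that add atoms: 1-bromo-3-methylbut-2-ene (prenyl bromide), CC(C)=CCBr
Why: Directed ortho-metalation at C2, the position flanked by both OMOM groups, then copper-assisted SN2 alkylation of the aryllithium.

**Step 6**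
Reactants: 8 1,3-bis(methoxymethoxy)-2-(3-methylbut-2-en-1-yl)benzene
Product: 10 1-iodo-2,4-bis(methoxymethoxy)-3-(3-methylbut-2-en-1-yl)benzene, via 4-lithio-1,3-bis(methoxymethoxy)-2-prenylbenzene 9 (not isolated)
Conditions: n-BuLi (1.2 equiv), TMEDA (1.2 equiv), THF, −20 to 0 °C; then I2 (1.3 equiv), −78 °C to rt; aq. Na2S2O3
Reagents that add atoms: iodine, II
Why: Second directed ortho-metalation at the only remaining ring position next to an OMOM group (C4 and C6 are equivalent), then iodinolysis of the aryllithium.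

**Step 7**
Reactants: 5 3-ethynyl-1,5-bis(methoxymethoxy)-2,4-bis(3-methylbut-2-en-1-yl)benzene; 10 1-iodo-2,4-bis(methoxymethoxy)-3-(3-methylbut-2-en-1-yl)benzene
Product: 11 3-{[2,4-bis(methoxymethoxy)-3-(3-methylbut-2-en-1-yl)phenyl]ethynyl}-1,5-bis(methoxymethoxy)-2,4-bis(3-methylbut-2-en-1-yl)benzene
Conditions: PdCl2(PPh3)2 (5 mol %), CuI (10 mol %), Et3N/DMF, 60 °C, degassed
Reagents that add atoms: none
Why: Sonogashira coupling of an aryl iodide with a terminal alkyne; the linear alkyne keeps the two flanking prenyl groups away from the metal, and MOM ethers and alkenes are inert.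

**Step 8**
Reactants: 11 tetrakis-MOM diaryl alkyne
Product: 12 4-{[3,5-dihydroxy-2,6-bis(3-methylbut-2-en-1-yl)phenyl]ethynyl}-2-(3-methylbut-2-en-1-yl)benzene-1,3-diol
Conditions: HCl (cat., ca. 0.3 M), MeOH/THF 3:1, 40 °C, Ar; NaHCO3 quench
Reagents that add atoms: none
Why: Acid-catalysed acetal exchange cleaves the four aryl MOM ethers (as dimethoxymethane) under conditions kept milder than those that protonate the prenyl alkenes or hydrate the alkyne.

**Step 9**
Reactants: 12 tetraol diaryl alkyne
Product: 13 2-[3,5-dihydroxy-2,6-bis(3-methylbut-2-en-1-yl)phenyl]-7-(3-methylbut-2-en-1-yl)-1-benzofuran-6-ol (target)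
Conditions: Cs2CO3 (30 mol %), DMF, 80 °C, Ar (degassed); aq. NH4Cl
Reagents that add atoms: none
Why: Base-catalysed 5-endo-dig hydroalkoxylation (cycloisomerisation) of the o-alkynylphenol; only the 3-OH is ortho to the alkyne, so only the benzofuran can form, and the non-acidic medium spares the o-prenylphenols.

## Compound list

1 | 3,5-dihydroxybenzaldehyde | O=Cc1cc(O)cc(O)c1 | starting material
2 | 3,5-bis(methoxymethoxy)benzaldehyde | O=Cc1cc(OCOC)cc(OCOC)c1 | intermediate
3 | 2,6-dibromo-3,5-bis(methoxymethoxy)benzaldehyde | O=Cc1c(Br)c(OCOC)cc(OCOC)c1Br | intermediate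
4 | 3,5-bis(methoxymethoxy)-2,6-bis(3-methylbut-2-en-1-yl)benzaldehyde | O=Cc1c(CC=C(C)C)c(OCOC)cc(OCOC)c1CC=C(C)C | intermediate
5 | 3-ethynyl-1,5-bis(methoxymethoxy)-2,4-bis(3-methylbut-2-en-1-yl)benzene | C#Cc1c(CC=C(C)C)c(OCOC)cc(OCOC)c1CC=C(C)C | intermediate
6 | 1,3-bis(methoxymethoxy)benzene | COCOc1cccc(OCOC)c1 | starting material
7 | [2,6-bis(methoxymethoxy)phenyl]lithium | [Li]c1c(OCOC)cccc1OCOC | intermediate (not isolated)
8 | 1,3-bis(methoxymethoxy)-2-(3-methylbut-2-en-1-yl)benzene | COCOc1cccc(OCOC)c1CC=C(C)C | intermediate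
9 | [2,4-bis(methoxymethoxy)-3-(3-methylbut-2-en-1-yl)phenyl]lithium | [Li]c1ccc(OCOC)c(CC=C(C)C)c1OCOC | intermediate (not isolated)
10 | 1-iodo-2,4-bis(methoxymethoxy)-3-(3-methylbut-2-en-1-yl)benzene | Ic1ccc(OCOC)c(CC=C(C)C)c1OCOC | intermediate
11 | 3-{[2,4-bis(methoxymethoxy)-3-(3-methylbut-2-en-1-yl)phenyl]ethynyl}-1,5-bis(methoxymethoxy)-2,4-bis(3-methylbut-2-en-1-yl)benzene | COCOc1ccc(C#Cc2c(CC=C(C)C)c(OCOC)cc(OCOC)c2CC=C(C)C)c(OCOC)c1CC=C(C)C | intermediate
12 | 4-{[3,5-dihydroxy-2,6-bis(3-methylbut-2-en-1-yl)phenyl]ethynyl}-2-(3-methylbut-2-en-1-yl)benzene-1,3-diol | Oc1ccc(C#Cc2c(CC=C(C)C)c(O)cc(O)c2CC=C(C)C)c(O)c1CC=C(C)C | intermediate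
13 | 2-[3,5-dihydroxy-2,6-bis(3-methylbut-2-en-1-yl)phenyl]-7-(3-methylbut-2-en-1-yl)-1-benzofuran-6-ol | CC(C)=CCc1c(O)cc(O)c(CC=C(C)C)c1-c1cc2ccc(O)c(CC=C(C)C)c2o1 | target

## Summary

Total step count: 9.
Longest linear sequence: 7 steps (steps 1, 2, 3, 4, 7, 8, 9); the B-ring branch is steps 5 and 6.

## Steps most likely to fail, with fallbacks

**Step 3 (double Stille prenylation).** Both C–Br bonds are flanked on two sides, and the prenyl stannane can give incomplete second coupling, some reverse-prenyl (γ) product or Pd-mediated carbonyl allylation. The fallback sets out from 3 and comes back at 4. Stille coupling of 3 with allyltributylstannane (Pd(PPh3)4, toluene, 110 °C) has no α/γ ambiguity and gives 3,5-bis(methoxymethoxy)-2,6-di(prop-2-en-1-yl)benzaldehyde F1. Olefin cross-metathesis of this with excess 2-methylbut-2-ene (Grubbs II, CH2Cl2, 40 °C) converts both allyl groups into prenyl groups, which is 4.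

**Step 6 (second ortho-lithiation and iodination).** The base may instead remove a proton from the benzylic/allylic CH2 of the prenyl group, giving low conversion or side-chain iodination. The fallback sets out from 8 and comes back at 11, replacing deprotonation by electrophilic substitution. NBS (1.0 equiv, DMF, −20 °C) brominates the very electron-rich ring para to an OMOM group to give 1-bromo-2,4-bis(methoxymethoxy)-3-(3-methylbut-2-en-1-yl)benzene F2. This is joined to 5 by a copper-free Sonogashira coupling (PdCl2(MeCN)2, XPhos, Cs2CO3, MeCN, 80 °C) to give 11.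

**Step 8 (acidic removal of four MOM groups).** Three o-prenylphenol units can close to 2,2-dimethylchromans and the electron-rich alkyne can hydrate under protic acid. The fallback sets out from 11 and comes back at 13, bypassing 12 and step 9. TESOTf with 2,2′-bipyridyl (MeCN, 0 °C to rt) exchanges the aryl MOM ethers directly for silyl ethers without protic acid, giving 4-{[3,5-bis(triethylsilyloxy)-2,6-bis(3-methylbut-2-en-1-yl)phenyl]ethynyl}-2-(3-methylbut-2-en-1-yl)-1,3-bis(triethylsilyloxy)benzene F3. TBAF (THF, 60 °C) then removes the four silyl groups and the liberated phenoxide closes the benzofuran in the same flask, giving 13.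

## Further compounds

F1 | step 3 | 3,5-bis(methoxymethoxy)-2,6-di(prop-2-en-1-yl)benzaldehyde | O=Cc1c(CC=C)c(OCOC)cc(OCOC)c1CC=C
F2 | step 6 | 1-bromo-2,4-bis(methoxymethoxy)-3-(3-methylbut-2-en-1-yl)benzene | Brc1ccc(OCOC)c(CC=C(C)C)c1OCOC
F3 | step 8 | 4-{[3,5-bis(triethylsilyloxy)-2,6-bis(3-methylbut-2-en-1-yl)phenyl]ethynyl}-2-(3-methylbut-2-en-1-yl)-1,3-bis(triethylsilyloxy)benzene | CC[Si](CC)(CC)Oc1ccc(C#Cc2c(CC=C(C)C)c(O[Si](CC)(CC)CC)cc(O[Si](CC)(CC)CC)c2CC=C(C)C)c(O[Si](CC)(CC)CC)c1CC=C(C)C
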